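## The problem

The target, (3R)-3-(5-hydroxy-2,2-dimethyl-2H-chromen-6-yl)-8-(3-methylbut-2-en-1-yl)chroman-7-ol (35), is an isoflavan. Ring A is fused to the oxygen ring C (O1, C2, C3, C4, C4a, C5–C8, C8a), and C3 carries ring B. Ring B has a free 2′-OH and is fused across C3′/C4′ to a 2,2-dimethyl-2H-pyran. Ring A has a free 7-OH and a prenyl group at C8, wedged between O7 and O1.

C3 is the only stereocenter. It is benzylic and has no neighbour that could direct it, so it must be set by an external controller and afterwards kept out of any position α to a carbonyl group.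

Ring A poses a regiochemical problem. C6 and C8 are both ortho to O7, so prenylation or metalation of a preformed resorcinol ring has to choose between them. Three phenolic oxygens (O1, O7, O2′) must also be told apart, and O2′ could close a five-membered ring onto C2.

Several groups are fragile. The ortho-prenyl phenol cyclises to a dimethylchroman in acid. The chromene is sensitive to acid and oxidants and opens reversibly under ultraviolet light. Three C=C bonds exclude hydrogenation and ozonolysis.

The feature that makes the key step possible is the run C7(OH)–C8(prenyl)–C8a(O)–C4a(CH2) with C5 and C6 unsubstituted. This is the substitution pattern of the phenol formed from a 2-alkyl vinylketene and a siloxyalkyne bearing the prenyl group, so ring A can be grown around the prenyl group and emerges with O7 free and the C8a oxygen silylated.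

## Retrosynthesis

**Ring C and the last protecting group.** Target 35 is traced to its 2′-O-MOM ether 34, and ring C of 34 is opened at O1–C2 to give phenol–alcohol 33. Cutting this C–O bond, rather than a C–C bond of ring C, lets C3 be set on an open chain. The forward closure is a 6-membered etherification at a CH2 group, which cannot touch C3. The MOM group on O2′ is needed until after this closure, because a free 2′-OH would compete through a 5-membered ring. The forward reaction must favour the C8a phenol over the C7 phenol; only the former can reach C2 intramolecularly.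

**Ring A.** Triol 33 is the desilylated form of 32. In 32 the bonds C7–C8, C8a–C4a and C6–C7 are cut, which dissolves ring A into diazo vinyl ketone 22 and siloxyalkyne 27. The neighbouring option, prenylating an intact resorcinol ring, must discriminate C8 from C6. The benzannulation has no such choice, since the prenyl group is already on the alkyne carbon that becomes C8. It also delivers O7 as a free phenol and the C8a oxygen as a silyl ether, the differentiation the ring C closure needs. The precursors are an open chain carrying C3 and a six-carbon alkyne. The forward step must generate vinylketene 28 by Wolff rearrangement without exciting the chromene, which is why long-wavelength light is specified, and the ketene must find the alkyne before anything else.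

**Siloxyalkyne.** The O–Si bond of 27 is cut to ynolate 26, which is traced to methyl ester 24 by an ester homologation that inserts one carbon, the carbon that becomes C8. The ester must therefore already be the β,γ-unsaturated 4-methylpent-3-enoate. A γ,δ-unsaturated ester from a Claisen rearrangement would place a homoprenyl chain on the alkyne. Ester 24 comes from commercial acid 23. The forward reaction must add to the ester carbonyl faster than it deprotonates the doubly activated α-CH2.

**Diazo ketone.** The diazo group of 22 is removed to give vinyl ketone 19, whose only enolisable position is the carbon that becomes C4a, so the site of diazo transfer is unambiguous. The bond between the carbonyl carbon and the vinyl group is then cut to aldehyde 17. The aldehyde goes back through alcohol 16 to terminal alkene 14 by anti-Markovnikov hydration. Each step removes a sensitive group, and 14 contains only the stereocenter, ring B and a silyl ether. The hydroboration must leave the chromene double bond alone.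

**Stereocenter.** Silyl ether 14 comes from alcohol 13 and that from imide 12. The C3–C4 bond of 12 is cut, leading to arylacetyl oxazolidinone 10 and an allyl electrophile. An auxiliary-controlled enolate alkylation is chosen over a catalytic arylation because its facial sense is predictable for ortho-alkoxy arylacetic acids. The (R)-auxiliary 8 gives the (2R) centre, which becomes (3R) in 35. The auxiliary is cleaved reductively at once, so C3 is next to a carbonyl group for only two steps.

**Ring B.** Imide 10 is made from arylacetic acid 7 and auxiliary 8. Acid 7 is the one-carbon homologue of aldehyde 4, reached through nitrile 6. Aldehyde 4 is the MOM ether of chromene aldehyde 3, which comes from the commercial aldehydes 1 and 2 in one chromenylation. The chromene is thus present from the first step and never has to be made by oxidation late in the synthesis. The homologation is kept entirely basic to spare the MOM acetal.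

## Roads not taken

**Alternative 1:** Both aryl–CH2 bonds of the prenyl units (C8–CH2 and C3′–CH2) are cut; the ring B prenyl group would later become the pyran.

- Forward step: the (3R)-isoflavan A2, with O7 and O2′ as MOM ethers and O4′ as a SEM ether, is lithiated twice (C8 between O1 and O7, C3′ between O2′ and O4′). Both sites are transmetalated to copper and prenylated in one operation to give A1.
- Merits: both target positions are flanked by two directing oxygens, the core A2 is a simple isoflavan, and two C–C bonds form at once.
- Weak points: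
  - C6 and C5′ are also ortho to a directing group, and the second lithiation must occur on an already anionic species.
  - Allyl transfer from copper can give branched as well as linear products.
  - After A1 the route still needs selective SEM removal and an oxidative cyclisation of the 3′-prenyl-4′-phenol to the chromene. That oxidation meets a second prenyl group and the benzylic C4–H of the isoflavan.
  - The end is an acidic removal of two MOM groups from a molecule with a prenyl phenol and a chromene.
  - A2 itself needs an enantioselective synthesis.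
- Comparison: this road is shorter in its longest linear sequence and more convergent than the chosen plan. The chosen plan offers a prenyl position fixed by construction, a chromene that is never made by oxidation next to another prenyl group, and a single MOM group to remove at the end.

**Alternative 2:** C3–C1′ and C4–C4a are cut, and C2 is added afterwards.

- Forward step: vinyl boronic ester A6 and the ring B Grignard reagent A5 form an ate complex. A palladium catalyst with a chiral ferrocenyl bisphosphine couples it with ring A bromide A4, so that the ring B aryl migrates from boron to carbon while ring A is delivered to the terminal carbon. The product is boronate A3 with C3 configured.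
- Follow-up: one-carbon homologation of the C–B bond and oxidation would supply C2 as a hydroxymethyl group, after which the end game of the chosen route applies.
- Merits: the stereocenter is set by a catalyst instead of an auxiliary, three components meet in one step, and the sequence would be clearly shorter.
- Weak points:
  - The migrating aryl group is ortho-alkoxy substituted and the bromide A4 carries a bulky ortho silyloxy group, a combination at the edge of what this coupling is known to tolerate.
  - Bromide and magnesium salts require a halide scavenger.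
  - A4 must itself be made with the prenyl group between two oxygens, which returns the regiochemical problem of ring A to classical aromatic chemistry.
- Comparison: the alternative wins on step count and on catalytic stereocontrol. The chosen plan offers a predictable, auxiliary-based C3 and a ring A whose substitution pattern needs no selective aromatic substitution.

**Alternative 3:** C3–C4 and O1–C2 are cut.

- Forward step: mild base converts the ring A 2-(tosylmethyl)phenol A9 into ortho-quinone methide A10. Arylacetaldehyde A8, activated as its enamine by a chiral diarylprolinol silyl ether, adds to the methide carbon, and the phenoxide closes onto the aldehyde carbon to give lactol A7.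
- Merits: ring C, the C3–C4 bond and the stereocenter form in one catalytic step, the shortest conceivable assembly.
- Weak points:
  - The new stereocenter in A7 is benzylic and α to a masked aldehyde. The lactol is in equilibrium with the open hydroxy aldehyde, so C3 can epimerise under the basic conditions that generate A10 and in the presence of the amine catalyst.
  - A8 is an electron-rich arylacetaldehyde that enolises and self-condenses readily.
  - The lactol must then be deoxygenated. The ionic route uses acid next to a prenyl group, a chromene and two MOM ethers; the alternative is reduction to the diol and a separate cyclisation.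
- Comparison: this road is by far the most step-economic. The chosen plan is longer but keeps C3 away from any carbonyl group after its second step and never has to deoxygenate C2.

Key step: step 16

Abbreviation used in names: ArB = 5-(methoxymethoxy)-2,2-dimethyl-2H-chromen-6-yl (ring B with its fused dimethylpyran; the MOM ether sits on the oxygen next to the point of attachment). TBS = tert-butyldimethylsilyl.

Step 1
Reactants: 1 resorcylaldehyde (2,4-dihydroxybenzaldehyde); 2 prenal (3-methylbut-2-enal)
Product: 3 chromene aldehyde (5-hydroxy-2,2-dimethyl-2H-chromene-6-carbaldehyde)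
Conditions: pyridine, 120 °C
Reagents that add atoms: none
Why: Chromenylation: condensation of the enal at C3 of the resorcinol followed by 6-electron oxa-electrocyclisation; the 2-OH is tied up in a hydrogen bond to the aldehyde, so the 4-OH closes the pyran and the angular 5-hydroxy-6-formyl chromene should be the main product.

Step 2
Reactants: 3 chromene aldehyde (5-hydroxy-2,2-dimethyl-2H-chromene-6-carbaldehyde)
Product: 4 MOM-protected chromene aldehyde (ArB-CHO)
Conditions: MOMCl, i-Pr2NEt, DMAP (cat.), CH2Cl2, 0 to 40 °C
Reagents that add atoms: chloromethyl methyl ether, COCCl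
Why: O-alkylation of the phenol to the acetal; the chelated ortho-hydroxy aldehyde reacts slowly but cleanly, and the MOM ether should resist every later basic, hydridic and organometallic step.

Step 3
Reactants: 4 MOM-protected chromene aldehyde (ArB-CHO)
Product: 6 arylacetonitrile (ArB-CH2CN), via vinyl formamide 5 (not isolated)
Conditions: TosMIC, KOt-Bu, DME, −50 °C; then MeOH, 65 °C
Reagents that add atoms: p-toluenesulfonylmethyl isocyanide, Cc1ccc(cc1)S(=O)(=O)C[N+]#[C-]
Why: van Leusen reductive cyanation: the isocyanide anion adds to the aldehyde, the oxazoline opens to formamide 5, and methanolysis removes the formyl group and expels sulfinate to give the homologous nitrile; every stage is basic, so acetal and chromene are not at risk.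

Step 4
Reactants: 6 arylacetonitrile (ArB-CH2CN)
Product: 7 arylacetic acid (ArB-CH2CO2H)
Conditions: KOH, EtOH–H2O, 85 °C; then aq. KHSO4 to pH 3, 0 °C
Reagents that add atoms: potassium hydroxide, [K+].[OH-]; water, O
Why: Alkaline nitrile hydrolysis; brief cold acidification should free the acid without cleaving the MOM acetal.

Step 5
Reactants: 7 arylacetic acid (ArB-CH2CO2H); 8 auxiliary ((4R)-4-benzyl-1,3-oxazolidin-2-one)
Product: 10 N-acyl oxazolidinone ((4R)-4-benzyl-3-(ArB-acetyl)-1,3-oxazolidin-2-one), via mixed pivalic anhydride 9 (not isolated)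
Conditions: PivCl, Et3N, THF, −20 °C; then 8, LiCl, rt
Reagents that add atoms: none
Why: N-acylation of the oxazolidinone by the mixed anhydride under LiCl/amine activation, a standard procedure for arylacetic acids that needs no strong base.

Step 6
Reactants: 10 N-acyl oxazolidinone ((4R)-4-benzyl-3-(ArB-acetyl)-1,3-oxazolidin-2-one)
Product: 12 allylated imide ((4R)-4-benzyl-3-[(2R)-2-ArB-pent-4-enoyl]-1,3-oxazolidin-2-one), via sodium enolate 11 (not isolated)
Conditions: NaN(SiMe3)2, THF, −78 °C; allyl iodide, −78 to −45 °C; AcOH
Reagents that add atoms: allyl iodide, C=CCI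
Why: Evans alkylation: the chelated (Z)-enolate 11 is attacked by the allyl halide on the face opposite the benzyl group, which with the (R)-auxiliary gives the (2R) centre (aryl ranks above allyl); the cold acetic acid quench guards the acidic α-aryl position against epimerisation.

Step 7
Reactants: 12 allylated imide ((4R)-4-benzyl-3-[(2R)-2-ArB-pent-4-enoyl]-1,3-oxazolidin-2-one)
Product: 13 pentenol ((2R)-2-ArB-pent-4-en-1-ol)
Conditions: LiBH4, MeOH (1 equiv), THF, 0 °C
Reagents that add atoms: none
Why: Reductive cleavage of the imide to the primary alcohol with recovery of the auxiliary; from here on C3 is no longer α to a carbonyl group and cannot epimerise.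

Step 8
Reactants: 13 pentenol ((2R)-2-ArB-pent-4-en-1-ol)
Product: 14 silyl ether (tert-butyl{[(2R)-2-ArB-pent-4-en-1-yl]oxy}dimethylsilane)
Conditions: TBSCl, imidazole, CH2Cl2, rt
Reagents that add atoms: tert-butyldimethylsilyl chloride, CC(C)(C)[Si](C)(C)Cl
Why: Silylation of a primary alcohol; the TBS ether masks the future C2 oxygen and is later removed by fluoride together with the aryl silyl ether.

Step 9
Reactants: 14 silyl ether (tert-butyl{[(2R)-2-ArB-pent-4-en-1-yl]oxy}dimethylsilane)
Product: 16 primary alcohol ((4R)-5-[(tert-butyldimethylsilyl)oxy]-4-ArB-pentan-1-ol), via B-alkyl-9-BBN 15 (not isolated)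
Conditions: 9-BBN, THF, 0 °C to rt; then NaOH, H2O2, 0 °C to rt
Reagents that add atoms: hydrogen peroxide, OO
Why: Hydroboration–oxidation; 9-BBN adds to the monosubstituted alkene with anti-Markovnikov sense and should ignore the cis-disubstituted chromene alkene, which is flanked by a quaternary carbon.

Step 10
Reactants: 16 primary alcohol ((4R)-5-[(tert-butyldimethylsilyl)oxy]-4-ArB-pentan-1-ol)
Product: 17 aldehyde ((4R)-5-[(tert-butyldimethylsilyl)oxy]-4-ArB-pentanal)
Conditions: Dess–Martin periodinane, NaHCO3, CH2Cl2, 0 °C to rt
Reagents that add atoms: none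
Why: Dess–Martin oxidation under bicarbonate buffer, neutral enough for the MOM acetal, the silyl ether and the chromene.

Step 11
Reactants: 17 aldehyde ((4R)-5-[(tert-butyldimethylsilyl)oxy]-4-ArB-pentanal)
Product: 18 allylic alcohol ((6R)-7-[(tert-butyldimethylsilyl)oxy]-6-ArB-hept-1-en-3-ol, both C3 epimers)
Conditions: CH2=CHMgBr, THF, −78 °C; aq. NH4Cl
Reagents that add atoms: vinylmagnesium bromide, C=C[Mg]Br
Why: Grignard addition to an unhindered aldehyde; the new carbinol centre forms without control and is erased in the next step.

Step 12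
Reactants: 18 allylic alcohol ((6R)-7-[(tert-butyldimethylsilyl)oxy]-6-ArB-hept-1-en-3-ol, both C3 epimers)
Product: 19 vinyl ketone ((6R)-7-[(tert-butyldimethylsilyl)oxy]-6-ArB-hept-1-en-3-one)
Conditions: Dess–Martin periodinane, NaHCO3, CH2Cl2, 0 °C
Reagents that add atoms: none
Why: Dess–Martin oxidation of the allylic alcohol; the unhindered enone is prone to polymerise and is to be carried on without storage.

Step 13
Reactants: 19 vinyl ketone ((6R)-7-[(tert-butyldimethylsilyl)oxy]-6-ArB-hept-1-en-3-one)
Product: 22 diazo vinyl ketone ((6R)-7-[(tert-butyldimethylsilyl)oxy]-4-diazo-6-ArB-hept-1-en-3-one), via lithium dienolate 20 (not isolated), via trifluoroacetyl diketone 21 (not isolated)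
Conditions: LiN(SiMe3)2, THF, −78 °C; CF3CO2CH2CF3, −78 °C; aq. NH4Cl; then MsN3, Et3N, H2O (1 equiv), MeCN, rt
Reagents that add atoms: methanesulfonyl azide, CS(=O)(=O)N=[N+]=[N-]
Why: Detrifluoroacetylative diazo transfer: kinetic deprotonation at the only enolisable carbon gives 20, Claisen acylation gives the activated diketone 21, and the sulfonyl azide transfers N2 to that carbon with loss of the trifluoroacetyl group as an acyl sulfonamide; this two-stage variant is the established route to α′-diazo enones, which direct diazo transfer does not give.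

Step 14
Reactants: 23 pyroterebic acid (4-methylpent-3-enoic acid)
Product: 24 methyl ester (methyl 4-methylpent-3-enoate)
Conditions: MeI, K2CO3, DMF, rt
Reagents that add atoms: iodomethane, CI
Why: Carboxylate O-alkylation; mild base at room temperature avoids the acid-catalysed lactonisation of this β,γ-unsaturated acid and should not move the double bond into conjugation.

Step 15
Reactants: 24 methyl ester (methyl 4-methylpent-3-enoate)
Product: 27 siloxyalkyne (triisopropyl[(5-methylhex-4-en-1-yn-1-yl)oxy]silane), via dibromo enolate 25 (not isolated), via lithium ynolate 26 (not isolated)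
Conditions: CH2Br2, lithium 2,2,6,6-tetramethylpiperidide, THF, −78 °C; LiN(SiMe3)2, −78 to −20 °C; n-BuLi, −78 °C to rt; i-Pr3SiCl, −78 °C to rt
Reagents that add atoms: dibromomethane, BrCBr; chlorotriisopropylsilane, CC(C)[Si](Cl)(C(C)C)C(C)C
Why: Kowalski ester homologation stopped at the ynolate: LiCHBr2 adds to the ester to give enolate 25, bromine–lithium exchange triggers migration of the prenyl-bearing carbon to the carbenoid carbon, and the resulting ynolate 26 is silylated on oxygen by the bulky chlorosilane; the inserted carbon places the prenyl group directly on the alkyne.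

Step 16
Reactants: 22 diazo vinyl ketone ((6R)-7-[(tert-butyldimethylsilyl)oxy]-4-diazo-6-ArB-hept-1-en-3-one); 27 siloxyalkyne (triisopropyl[(5-methylhex-4-en-1-yn-1-yl)oxy]silane)
Product: 32 ring A phenol (4-[(2R)-3-[(tert-butyldimethylsilyl)oxy]-2-ArB-propyl]-2-(3-methylbut-2-en-1-yl)-3-[(triisopropylsilyl)oxy]phenol), via vinylketene 28 (not isolated), via 4-vinylcyclobutenone 29 (not isolated), via dienylketene 30 (not isolated), via cyclohexadienone 31 (not isolated)
Conditions: 27 (1.5 equiv), ClCH2CH2Cl (degassed, 0.05 M), hν (405 nm LEDs), rt; then 80 °C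
Reagents that add atoms: none
Why: Light of 405 nm excites only the n→π* band of the diazo ketone (the chromene, which opens reversibly under ultraviolet light, is transparent there); N2 is lost and the vinyl group migrates (Wolff rearrangement) to give vinylketene 28. The ketene adds siloxyalkyne 27 in a polar, stepwise (2+2) cycloaddition: the nucleophilic alkyne carbon remote from oxygen attacks the ketene carbonyl carbon (C7–C8) and the oxygen-stabilised cation closes on the ketene α-carbon (C8a–C4a), giving 4-vinylcyclobutenone 29 with the prenyl group between the two oxygenated carbons. At 80 °C 29 opens by conrotatory 4-electron electrocyclic reaction to dienylketene 30, whose disrotatory 6-electron electrocyclisation forms C6–C7 and closes ring A as cyclohexadienone 31, which tautomerises to phenol 32. This is the Danheiser benzannulation in its diazo ketone variant, known for α′-diazo enones and triisopropylsiloxyalkynes. No stereocenter is created: the quaternary carbon of 29 is transient, and C3 is never part of an enol or a ketene, so it keeps its configuration. Regiochemistry is secured by the polarisation of the ynol ether. Chemoselectivity asks that vinyl migration outrun a 1,2-hydrogen shift from C4 in the ketocarbene (direct singlet excitation, a good migrating group) and that the ketene meet the alkyne before product phenol or a second ketene (alkyne in excess, dilute solution).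

Step 17
Reactants: 32 ring A phenol (4-[(2R)-3-[(tert-butyldimethylsilyl)oxy]-2-ArB-propyl]-2-(3-methylbut-2-en-1-yl)-3-[(triisopropylsilyl)oxy]phenol)
Product: 33 triol (4-[(2R)-3-hydroxy-2-ArB-propyl]-2-(3-methylbut-2-en-1-yl)benzene-1,3-diol)
Conditions: Bu4NF, THF (degassed), 0 °C to rt; aq. NH4Cl
Reagents that add atoms: none
Why: Fluoride cleaves the aryl triisopropylsilyl ether and the primary TBS ether in one operation, while the MOM acetal on O2′ is inert to fluoride.

Step 18
Reactants: 33 triol (4-[(2R)-3-hydroxy-2-ArB-propyl]-2-(3-methylbut-2-en-1-yl)benzene-1,3-diol)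
Product: 34 MOM-protected isoflavan ((3R)-3-ArB-8-(3-methylbut-2-en-1-yl)chroman-7-ol)
Conditions: PPh3, DIAD, THF (0.01 M), 0 °C to rt
Reagents that add atoms: none
Why: Intramolecular Mitsunobu etherification: the activated primary alcohol is displaced by the C8a phenol in a 6-exo-tet closure of ring C; the C7 phenol cannot reach C2, O2′ is capped so no 5-membered ring can form, and C3 is untouched because substitution occurs at the CH2 group.

Step 19
Reactants: 34 MOM-protected isoflavan ((3R)-3-ArB-8-(3-methylbut-2-en-1-yl)chroman-7-ol)
Product: 35 target ((3R)-3-(5-hydroxy-2,2-dimethyl-2H-chromen-6-yl)-8-(3-methylbut-2-en-1-yl)chroman-7-ol)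
Conditions: HCl (3 M aq.), MeOH, 40 °C
Reagents that add atoms: none
Why: Acid-catalysed methanolysis of the aryl MOM acetal; dilute acid at moderate temperature is the usual way to unmask prenylated phenols and should be mild enough to leave the prenyl phenol and the chromene intact.

## Compound list

1 | resorcylaldehyde (2,4-dihydroxybenzaldehyde) | O=Cc1ccc(O)cc1O | starting material
2 | prenal (3-methylbut-2-enal) | CC(C)=CC=O | starting material
3 | 5-hydroxy-2,2-dimethyl-2H-chromene-6-carbaldehyde | O=Cc1ccc2c(c1O)C=CC(C)(C)O2 | intermediate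
4 | 5-(methoxymethoxy)-2,2-dimethyl-2H-chromene-6-carbaldehyde (ArB-CHO) | COCOc1c(C=O)ccc2c1C=CC(C)(C)O2 | intermediate
5 | N-[2-ArB-1-(4-methylphenylsulfonyl)ethenyl]formamide | O=CNC(=Cc1ccc2c(c1OCOC)C=CC(C)(C)O2)S(=O)(=O)c1ccc(C)cc1 | intermediate (not isolated)
6 | ArB-acetonitrile | N#CCc1ccc2c(c1OCOC)C=CC(C)(C)O2 | intermediate
7 | ArB-acetic acid | OC(=O)Cc1ccc2c(c1OCOC)C=CC(C)(C)O2 | intermediate
8 | (4R)-4-benzyl-1,3-oxazolidin-2-one | O=C1N[C@H](Cc2ccccc2)CO1 | starting material
9 | mixed anhydride of 7 and pivalic acid | CC(C)(C)C(=O)OC(=O)Cc1ccc2c(c1OCOC)C=CC(C)(C)O2 | intermediate (not isolated)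
10 | (4R)-4-benzyl-3-(ArB-acetyl)-1,3-oxazolidin-2-one | O=C(Cc1ccc2c(c1OCOC)C=CC(C)(C)O2)N1[C@H](Cc2ccccc2)COC1=O | intermediate
11 | sodium (Z)-enolate of 10 | [Na+].[O-]/C(=C\c1ccc2c(c1OCOC)C=CC(C)(C)O2)N1[C@H](Cc2ccccc2)COC1=O | intermediate (not isolated)
12 | (4R)-4-benzyl-3-[(2R)-2-ArB-pent-4-enoyl]-1,3-oxazolidin-2-one | C=CC[C@H](c1ccc2c(c1OCOC)C=CC(C)(C)O2)C(=O)N1[C@H](Cc2ccccc2)COC1=O | intermediate
13 | (2R)-2-ArB-pent-4-en-1-ol | C=CC[C@H](c1ccc2c(c1OCOC)C=CC(C)(C)O2)CO | intermediate
14 | tert-butyl{[(2R)-2-ArB-pent-4-en-1-yl]oxy}dimethylsilane | C=CC[C@H](c1ccc2c(c1OCOC)C=CC(C)(C)O2)CO[Si](C)(C)C(C)(C)C | intermediate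
15 | 9-[(4R)-5-(TBS-oxy)-4-ArB-pentyl]-9-borabicyclo[3.3.1]nonane | CC(C)(C)[Si](C)(C)OC[C@@H](c1ccc2c(c1OCOC)C=CC(C)(C)O2)CCCB1C2CCCC1CCC2 | intermediate (not isolated)
16 | (4R)-5-(TBS-oxy)-4-ArB-pentan-1-ol | CC(C)(C)[Si](C)(C)OC[C@@H](c1ccc2c(c1OCOC)C=CC(C)(C)O2)CCCO | intermediate
17 | (4R)-5-(TBS-oxy)-4-ArB-pentanal | CC(C)(C)[Si](C)(C)OC[C@@H](c1ccc2c(c1OCOC)C=CC(C)(C)O2)CCC=O | intermediate
18 | (6R)-7-(TBS-oxy)-6-ArB-hept-1-en-3-ol (both C3 epimers) | CC(C)(C)[Si](C)(C)OC[C@@H](c1ccc2c(c1OCOC)C=CC(C)(C)O2)CCC(O)C=C | intermediate
19 | (6R)-7-(TBS-oxy)-6-ArB-hept-1-en-3-one | CC(C)(C)[Si](C)(C)OC[C@@H](c1ccc2c(c1OCOC)C=CC(C)(C)O2)CCC(=O)C=C | intermediate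
20 | lithium (6R)-7-(TBS-oxy)-6-ArB-hepta-1,3-dien-3-olate | CC(C)(C)[Si](C)(C)OC[C@@H](c1ccc2c(c1OCOC)C=CC(C)(C)O2)CC=C([O-])C=C.[Li+] | intermediate (not isolated)
21 | (6R)-7-(TBS-oxy)-6-ArB-4-(trifluoroacetyl)hept-1-en-3-one | CC(C)(C)[Si](C)(C)OC[C@@H](c1ccc2c(c1OCOC)C=CC(C)(C)O2)CC(C(=O)C(F)(F)F)C(=O)C=C | intermediate (not isolated)
22 | (6R)-7-(TBS-oxy)-4-diazo-6-ArB-hept-1-en-3-one | CC(C)(C)[Si](C)(C)OC[C@@H](c1ccc2c(c1OCOC)C=CC(C)(C)O2)CC(=[N+]=[N-])C(=O)C=C | intermediate
23 | 4-methylpent-3-enoic acid | CC(C)=CCC(=O)O | starting material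
24 | methyl 4-methylpent-3-enoate | CC(C)=CCC(=O)OC | intermediate
25 | lithium 1,1-dibromo-5-methylhexa-1,4-dien-2-olate | CC(C)=CCC([O-])=C(Br)Br.[Li+] | intermediate (not isolated)
26 | lithium 5-methylhex-4-en-1-yn-1-olate | CC(C)=CCC#C[O-].[Li+] | intermediate (not isolated)
27 | triisopropyl[(5-methylhex-4-en-1-yn-1-yl)oxy]silane | CC(C)=CCC#CO[Si](C(C)C)(C(C)C)C(C)C | intermediate
28 | (4R)-5-(TBS-oxy)-2-ethenyl-4-ArB-pent-1-en-1-one (vinylketene) | CC(C)(C)[Si](C)(C)OC[C@@H](c1ccc2c(c1OCOC)C=CC(C)(C)O2)CC(C=C)=C=O | intermediate (not isolated)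
29 | 4-ethenyl-4-[(2R)-3-(TBS-oxy)-2-ArB-propyl]-2-(3-methylbut-2-en-1-yl)-3-[(triisopropylsilyl)oxy]cyclobut-2-en-1-one (both C4 epimers) | CC(C)(C)[Si](C)(C)OC[C@@H](c1ccc2c(c1OCOC)C=CC(C)(C)O2)CC1(C=C)C(=O)C(CC=C(C)C)=C1O[Si](C(C)C)(C(C)C)C(C)C | intermediate (not isolated)
30 | (3E)-4-[(2R)-3-(TBS-oxy)-2-ArB-propyl]-2-(3-methylbut-2-en-1-yl)-3-[(triisopropylsilyl)oxy]hexa-1,3,5-trien-1-one (vinyl cis to the ketene carbon) | CC(C)(C)[Si](C)(C)OC[C@@H](c1ccc2c(c1OCOC)C=CC(C)(C)O2)C/C(C=C)=C(O[Si](C(C)C)(C(C)C)C(C)C)/C(CC=C(C)C)=C=O | intermediate (not isolated)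
31 | 4-[(2R)-3-(TBS-oxy)-2-ArB-propyl]-2-(3-methylbut-2-en-1-yl)-3-[(triisopropylsilyl)oxy]cyclohexa-2,4-dien-1-one | CC(C)(C)[Si](C)(C)OC[C@@H](c1ccc2c(c1OCOC)C=CC(C)(C)O2)CC1=CCC(=O)C(CC=C(C)C)=C1O[Si](C(C)C)(C(C)C)C(C)C | intermediate (not isolated)
32 | 4-[(2R)-3-(TBS-oxy)-2-ArB-propyl]-2-(3-methylbut-2-en-1-yl)-3-[(triisopropylsilyl)oxy]phenol | CC(C)(C)[Si](C)(C)OC[C@@H](c1ccc2c(c1OCOC)C=CC(C)(C)O2)Cc1ccc(O)c(CC=C(C)C)c1O[Si](C(C)C)(C(C)C)C(C)C | intermediate
33 | 4-[(2R)-3-hydroxy-2-ArB-propyl]-2-(3-methylbut-2-en-1-yl)benzene-1,3-diol | OC[C@@H](c1ccc2c(c1OCOC)C=CC(C)(C)O2)Cc1ccc(O)c(CC=C(C)C)c1O | intermediate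
34 | (3R)-3-ArB-8-(3-methylbut-2-en-1-yl)chroman-7-ol | CC(C)=CCc1c(O)ccc2c1OC[C@@H](c1ccc3c(c1OCOC)C=CC(C)(C)O3)C2 | intermediate
35 | (3R)-3-(5-hydroxy-2,2-dimethyl-2H-chromen-6-yl)-8-(3-methylbut-2-en-1-yl)chroman-7-ol | CC(C)=CCc1c(O)ccc2c1OC[C@@H](c1ccc3c(c1O)C=CC(C)(C)O3)C2 | target

## Step count and risk

Total: 19 steps. Longest linear sequence: 17 steps (steps 1–13 and 16–19). The siloxyalkyne arm is 2 steps (14 and 15).

**Step 16 (key step).**
- What may go wrong:
  - A 1,2-hydrogen shift from C4 in the ketocarbene competes with vinyl migration, diverting material to a cross-conjugated dienone.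
  - The unhindered vinylketene is lost to dimerisation or to acylation of the product phenol.
  - The thermal opening of the cyclobutenone stalls.
- Fallback: ring A is taken from an aromatic block instead of being built, setting out from aldehyde 1 and enolate 11 (from imide 10) and rejoining at triol 33.
  - C-prenylation of 1 with prenyl bromide in aqueous KOH gives 2,4-dihydroxy-3-(3-methylbut-2-en-1-yl)benzaldehyde F1.
  - Silylation with i-Pr3SiOTf and 2,6-lutidine gives the bis(triisopropylsilyl) ether F2.
  - NaBH4 in MeOH gives the benzylic alcohol F3.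
  - CBr4 and PPh3 give the benzylic bromide F4.
  - Alkylation of enolate 11 with F4 at −78 °C gives the imide F5, with the same facial control as in step 6.
  - LiBH4 gives the alcohol F6, and Bu4NF removes both aryl silyl ethers to return triol 33.
  - The price is the C6/C8/O-selectivity of the first prenylation, which the benzannulation was designed to avoid.

**Step 13.**
- What may go wrong:
  - Conjugate addition of the amide base or of enolate 20 to unreacted vinyl ketone leads to oligomerisation before acylation.
  - The diazo enone decomposes on standing by dipolar addition to its own enone.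
- Fallback: the enolate is made without amide base in the presence of enone, setting out from 19 and rejoining at dienolate 20.
  - Soft enolisation with Me3SiOTf and Et3N in CH2Cl2 at 0 °C gives the 2-(trimethylsilyloxy)diene F7, which can be freed from residual enone.
  - MeLi in THF at 0 °C cleaves the O–Si bond and regenerates lithium dienolate 20 free of amine, which is acylated and carried on as in step 13.

**Step 15.**
- What may go wrong:
  - LiCHBr2 or the amide deprotonates the doubly activated α-CH2 of the β,γ-unsaturated ester instead of adding to the carbonyl group.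
  - The excess alkyllithium metalates the propargylic/allylic CH2 of ynolate 26.
  - Silylation occurs on carbon.
- Fallback: the alkyne is made first and oxidised afterwards, setting out from ester 24 and rejoining at ynolate 26.
  - i-Bu2AlH at −78 °C gives 4-methylpent-3-enal F8.
  - CBr4 and PPh3 give 1,1-dibromo-5-methylhexa-1,4-diene F9.
  - Two equivalents of n-BuLi give (5-methylhex-4-en-1-yn-1-yl)lithium F10.
  - Oxidation of F10 with LiOOt-Bu (from t-BuOOH and LiN(SiMe3)2) delivers ynolate 26, which is silylated as in step 15.

**Step 19.**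
- What may go wrong:
  - Acid-catalysed addition of the C7 phenol to the prenyl double bond closes a dimethylchroman ring.
  - The chromene is hydrated or oligomerised before the acetal is fully cleaved.
- Fallback: the acetal is cleaved without protic acid, setting out from 34 and rejoining at 35.
  - Me3SiOTf and 2,2′-bipyridyl in CH2Cl2 at 0 °C convert the aryl MOM ether into an aryl silyl ether and silylate the free phenol, giving the bis(trimethylsilyl) ether F11 of the target.
  - Water hydrolyses F11 to 35 at neutral pH.

## Further compounds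

F1 | step 16 | 2,4-dihydroxy-3-(3-methylbut-2-en-1-yl)benzaldehyde | CC(C)=CCc1c(O)ccc(C=O)c1O
F2 | step 16 | 3-(3-methylbut-2-en-1-yl)-2,4-bis[(triisopropylsilyl)oxy]benzaldehyde | CC(C)=CCc1c(O[Si](C(C)C)(C(C)C)C(C)C)ccc(C=O)c1O[Si](C(C)C)(C(C)C)C(C)C
F3 | step 16 | {3-(3-methylbut-2-en-1-yl)-2,4-bis[(triisopropylsilyl)oxy]phenyl}methanol | CC(C)=CCc1c(O[Si](C(C)C)(C(C)C)C(C)C)ccc(CO)c1O[Si](C(C)C)(C(C)C)C(C)C
F4 | step 16 | 1-(bromomethyl)-3-(3-methylbut-2-en-1-yl)-2,4-bis[(triisopropylsilyl)oxy]benzene | CC(C)=CCc1c(O[Si](C(C)C)(C(C)C)C(C)C)ccc(CBr)c1O[Si](C(C)C)(C(C)C)C(C)C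
F5 | step 16 | (4R)-4-benzyl-3-{(2R)-2-ArB-3-[3-(3-methylbut-2-en-1-yl)-2,4-bis(triisopropylsilyloxy)phenyl]propanoyl}-1,3-oxazolidin-2-one | CC(C)=CCc1c(O[Si](C(C)C)(C(C)C)C(C)C)ccc(C[C@H](c2ccc3c(c2OCOC)C=CC(C)(C)O3)C(=O)N2[C@H](Cc3ccccc3)COC2=O)c1O[Si](C(C)C)(C(C)C)C(C)C
F6 | step 16 | (2R)-2-ArB-3-[3-(3-methylbut-2-en-1-yl)-2,4-bis(triisopropylsilyloxy)phenyl]propan-1-ol | CC(C)=CCc1c(O[Si](C(C)C)(C(C)C)C(C)C)ccc(C[C@H](c2ccc3c(c2OCOC)C=CC(C)(C)O3)CO)c1O[Si](C(C)C)(C(C)C)C(C)C
F7 | step 13 | (6R)-7-(TBS-oxy)-6-ArB-3-(trimethylsilyloxy)hepta-1,3-diene | CC(C)(C)[Si](C)(C)OC[C@@H](c1ccc2c(c1OCOC)C=CC(C)(C)O2)CC=C(O[Si](C)(C)C)C=C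
F8 | step 15 | 4-methylpent-3-enal | CC(C)=CCC=O
F9 | step 15 | 1,1-dibromo-5-methylhexa-1,4-diene | CC(C)=CCC=C(Br)Br
F10 | step 15 | (5-methylhex-4-en-1-yn-1-yl)lithium | [Li]C#CCC=C(C)C
F11 | step 19 | bis(trimethylsilyl) ether of 35 at O7 and O2′ | CC(C)=CCc1c(O[Si](C)(C)C)ccc2c1OC[C@@H](c1ccc3c(c1O[Si](C)(C)C)C=CC(C)(C)O3)C2
A1 | alternative 1 | (3R)-7,2′-bis(methoxymethoxy)-8,3′-bis(3-methylbut-2-en-1-yl)-4′-{[2-(trimethylsilyl)ethoxy]methoxy}isoflavan | COCOc1ccc2c(c1CC=C(C)C)OC[C@@H](c1ccc(OCOCC[Si](C)(C)C)c(CC=C(C)C)c1OCOC)C2
A2 | alternative 1 | (3R)-7,2′-bis(methoxymethoxy)-4′-{[2-(trimethylsilyl)ethoxy]methoxy}isoflavan | COCOc1ccc2c(c1)OC[C@@H](c1ccc(OCOCC[Si](C)(C)C)cc1OCOC)C2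
A3 | alternative 2 | 2-{(1R)-1-ArB-2-[2,4-bis(TBS-oxy)-3-(3-methylbut-2-en-1-yl)phenyl]ethyl}-4,4,5,5-tetramethyl-1,3,2-dioxaborolane | CC1(C)OB(OC1(C)C)[C@@H](c1ccc2c(c1OCOC)C=CC(C)(C)O2)Cc1ccc(O[Si](C)(C)C(C)(C)C)c(CC=C(C)C)c1O[Si](C)(C)C(C)(C)C
A4 | alternative 2 | 1-bromo-2,4-bis(TBS-oxy)-3-(3-methylbut-2-en-1-yl)benzene | CC(C)=CCc1c(O[Si](C)(C)C(C)(C)C)ccc(Br)c1O[Si](C)(C)C(C)(C)C
A5 | alternative 2 | ArB-magnesium bromide | COCOc1c([Mg]Br)ccc2c1C=CC(C)(C)O2
A6 | alternative 2 | 2-ethenyl-4,4,5,5-tetramethyl-1,3,2-dioxaborolane | C=CB1OC(C)(C)C(C)(C)O1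
A7 | alternative 3 | (3R)-7-(methoxymethoxy)-3-ArB-8-(3-methylbut-2-en-1-yl)chroman-2-ol (both C2 anomers) | CC(C)=CCc1c(OCOC)ccc2c1OC(O)[C@@H](c1ccc3c(c1OCOC)C=CC(C)(C)O3)C2
A8 | alternative 3 | ArB-acetaldehyde | O=CCc1ccc2c(c1OCOC)C=CC(C)(C)O2
A9 | alternative 3 | 3-(methoxymethoxy)-2-(3-methylbut-2-en-1-yl)-6-[(4-methylphenylsulfonyl)methyl]phenol | Cc1ccc(cc1)S(=O)(=O)Cc1ccc(OCOC)c(CC=C(C)C)c1O
A10 | alternative 3 | 3-(methoxymethoxy)-6-methylidene-2-(3-methylbut-2-en-1-yl)cyclohexa-2,4-dien-1-one | C=C1C=CC(OCOC)=C(CC=C(C)C)C1=O
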